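The cyclohexane ring C1–C2–C3–C4–C5–C16 (locants in the remark below) is read as a cyclohexene: the C1 oxygen and C3 methyl are the 1- and 3-substituents of a butadiene, and the C5–C16 ring-fusion bond is the α,β-bond of a 2-alkylcyclopentenone whose carbonyl is C8. A catalytic enantioselective Diels–Alder reaction of enone 4 with silyl dienol ether 6 therefore forms C4–C5 and C1–C16 at once and sets the quaternary C16, C5 and C1. Afterwards the C8 ketone becomes the C8=C9 alkene (Wittig), the azonane is closed at N12–C13, C3 is hydrated under C1–OH control, and C7 is oxidised last.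

Key step: step 3

Remark on locants (used in all names): C1 = CH–O carbon of the cyclohexane, C2, C3 = methyl-bearing carbon, C4, C5 = ring-fusion CH, C6, C7 = ketone carbon of the target, C8=C9 = alkene, C10, C11, N12, C13, C14, C15, C16 = quaternary carbon. Cyclohexane = C1–C5 and C16; cyclopentane = C5–C8 and C16; azonane = C8–C16 through N12.

Assumption: 2-iodocyclopent-2-en-1-one (1) and phosphonium salt 8 are bought. The catalyst of step 3 is assumed to shield the α-alkyl enone as it does the parent cycloalkenones; both antipodes of the catalyst are equally available.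

Step 1
Reactants: 1 2-iodocyclopent-2-en-1-one; 2 tert-butyl(dimethyl)(prop-2-en-1-yloxy)silane
Product: 4 2-[3-(tert-butyldimethylsilyloxy)propyl]cyclopent-2-en-1-one, via alkylborane 3 (not isolated)
Conditions: 9-BBN, THF, rt; then 1, PdCl2(dppf) (cat.), AsPh3 (cat.), Cs2CO3, DMF/THF/H2O, rt
Reagents that add atoms: none
Why: Anti-Markovnikov hydroboration of the allyl ether followed by B-alkyl Suzuki–Miyaura coupling with the 2-iodoenone is a standard route to 2-alkylcyclopent-2-enones and creates no stereocenter.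

Step 2
Reactants: 5 3-methylbut-2-enal
Product: 6 (E)-[(3-methylbuta-1,3-dien-1-yl)oxy]tri(propan-2-yl)silane
Conditions: iPr3SiOTf, Et3N, Et2O, 0 °C → rt
Reagents that add atoms: triisopropylsilyl trifluoromethanesulfonate, CC(C)[Si](OS(=O)(=O)C(F)(F)F)(C(C)C)C(C)C
Why: Silyl dienol ether formation (O-silylation of the enal, then γ-deprotonation of the s-trans oxocarbenium ion by the amine) gives the 1-silyloxy-1,3-diene with E geometry at C1=C2.

Step 3
Reactants: 4 2-[3-(tert-butyldimethylsilyloxy)propyl]cyclopent-2-en-1-one; 6 (E)-[(3-methylbuta-1,3-dien-1-yl)oxy]tri(propan-2-yl)silane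
Product: 7 (3aR,7S,7aR)-7a-[3-(tert-butyldimethylsilyloxy)propyl]-5-methyl-7-(triisopropylsilyloxy)-2,3,3a,4,7,7a-hexahydro-1H-inden-1-one (route locants 1S,5R,16R; C1–O cis to C8; cis ring fusion)
Conditions: 3,3-diphenyl-1-(o-tolyl)hexahydropyrrolo[1,2-c][1,3,2]oxazaborole (20 mol %, whichever enantiomer leads to the 1S,5R,16R adduct), HNTf2 (18 mol %), CH2Cl2, −78 → −40 °C
Reagents that add atoms: none
Why: The protonated oxazaborolidine binds the C8 carbonyl of 4 and lowers the enone LUMO, and the silyl dienol ether adds in a concerted but asynchronous normal-demand [4+2] cycloaddition in which C4–C5 runs ahead of C1–C16. The closest known reaction types are the catalytic enantioselective Diels–Alder reaction of cycloalkenones and the Lewis acid promoted addition of 1-silyloxydienes to 2-alkylcycloalkenones, which gives cis-fused bicycles with an angular quaternary carbon. The cyclohexene ring C1–C2–C3–C4–C5–C16 is closed by intermolecular [4+2] annulation, suprafacial on both partners, so the C5–C16 fusion is cis. C1 follows from the E geometry of the diene and the endo transition state (cyclopentenone ring under the diene), which places C1–O cis to C8, while the absolute sense at C16, C5 and C1 is set by the catalyst, whose aryl groups cover one face of the bound enone so that the diene adds to the face that is Si at both C5 and C16. Regiochemistry is secured twice, since both the 1-silyloxy and the 3-methyl group make C4 the nucleophilic diene terminus, which attacks the β-carbon C5. The step needs face selectivity on an α-substituted enone, its least certain point, and the hindered triisopropylsilyl group on the diene to suppress silyl transfer to the acid.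

Step 4
Reactants: 7 Diels–Alder adduct (1S,5R,16R); 8 [3-(tert-butoxycarbonylamino)propyl]triphenylphosphonium bromide
Product: 10 Boc-aminopropylidene compound (1S,5R,16S,8Z): 7 with C8=O replaced by C8=C9H–C10H2–C11H2–NHBoc and C10 syn to C16, via ylide 9 (not isolated)
Conditions: 8 (3 equiv), KN(SiMe3)2 (6 equiv), THF, 0 °C; then 7, rt → 60 °C
Reagents that add atoms: none
Why: Wittig olefination with a non-stabilised ylide (the second equivalent of base removes the carbamate N–H) is precedented on α-quaternary cyclopentanones of the 17-oxo-steroid type, which under kinetic oxaphosphetane control give the alkene whose new chain lies syn to the quaternary carbon, here C10 syn to C16 as the azonane requires.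

Step 5
Reactants: 10 Boc-aminopropylidene compound (1S,5R,16S,8Z)
Product: 11 bromide (1S,5R,16S,8Z): 10 with C13–Br in place of C13–OSi(tBu)Me2
Conditions: Ph3PBr2, CH2Cl2, 0 °C → rt
Reagents that add atoms: triphenylphosphine dibromide, BrP(Br)(c1ccccc1)(c1ccccc1)c1ccccc1
Why: Direct conversion of a silyl ether into a bromide with Ph3PBr2 (O-phosphonium formation, then SN2 by bromide) is selective for the unhindered primary tert-butyldimethylsilyl ether over the neopentyl-type secondary triisopropylsilyl ether and creates no stereocenter.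

Step 6
Reactants: 11 bromide (1S,5R,16S,8Z)
Product: 12 tricyclic N-Boc azonane (1S,5R,16S,8Z): N12 bonded to C11 and C13, C1–OSi(iPr)3, C2=C3(CH3)
Conditions: KOtBu, Bu4NI (cat.), THF, high dilution, 0 → 45 °C
Reagents that add atoms: none
Why: Intramolecular SN2 N-alkylation of the potassium carbamate (9-exo-tet) at high dilution closes the azonane, a ring closure precedented for Boc-carbamates and primary halides on this ring system, the Z alkene and the quaternary carbon holding the two chains together.

Step 7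
Reactants: 12 tricyclic N-Boc azonane (1S,5R,16S,8Z)
Product: 13 allylic alcohol (1S,5R,16S,8Z): 12 with free C1–OH
Conditions: Bu4NF, THF, rt → 45 °C
Reagents that add atoms: none
Why: Fluoride-mediated desilylation of the hindered triisopropylsilyl ether frees the C1 allylic alcohol without touching a stereocenter.

Step 8
Reactants: 13 allylic alcohol (1S,5R,16S,8Z)
Product: 14 epoxy alcohol (1R,2R,3S,5R,16S,8Z): C2–C3 epoxide cis to C1–OH
Conditions: VO(acac)2 (cat.), tBuOOH, CH2Cl2, 0 °C → rt
Reagents that add atoms: tert-butyl hydroperoxide, CC(C)(C)OO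
Why: Hydroxyl-directed epoxidation (vanadium alkoxide–alkylperoxide complex) delivers oxygen to the face of C2=C3 syn to C1–OH, which sets C2 and C3, and ignores the non-allylic C8=C9 alkene.

Step 9
Reactants: 14 epoxy alcohol (1R,2R,3S,5R,16S,8Z)
Product: 15 diol (1S,3S,5R,16S,8Z): C1–OH and C3–OH cis, C3–CH3 trans to both
Conditions: LiEt3BH, THF, 0 °C → rt; aqueous work-up
Reagents that add atoms: none
Why: Regioselective SN2 hydride opening of the trisubstituted epoxide at the less substituted C2 (anti, trans-diaxial) leaves the oxygen on C3 on the face of C1–OH, so the tertiary carbinol is formed cis-1,3 with the methyl trans.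

Step 10
Reactants: 15 diol (1S,3S,5R,16S,8Z)
Product: 16 diacetate (1S,3S,5R,16S,8Z)
Conditions: Ac2O, DMAP, Et3N, CH2Cl2, rt → 40 °C
Reagents that add atoms: acetic anhydride, CC(=O)OC(C)=O
Why: DMAP-catalysed acylation esterifies the secondary alcohol at once and the tertiary alcohol on warming, the Boc-protected nitrogen being inert.

Step 11
Reactants: 16 diacetate (1S,3S,5R,16S,8Z)
Product: 17 allylic alcohol (1S,3S,5R,16S; either C7 epimer): 16 with OH at C7, alkene geometry unchanged
Conditions: SeO2 (cat.), tBuOOH, CH2Cl2, rt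
Reagents that add atoms: selenium dioxide, O=[Se]=O; tert-butyl hydroperoxide, CC(C)(C)OO
Why: SeO2 allylic oxidation (ene reaction, then [2,3]-sigmatropic shift) attacks the CH2 on the disubstituted terminus of the trisubstituted alkene, which is C7 because C16 carries no hydrogen, as in the 16-hydroxylation of steroidal 17(20)-alkenes; the new C7 stereocenter is removed in step 12.

Step 12
Reactants: 17 allylic alcohol (C7 epimers)
Product: 18 N-Boc enone (1S,3S,5S,16S,8E): C7 ketone conjugated with C8=C9, C10 still syn to C16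
Conditions: 1,1,1-triacetoxy-1λ5,2-benziodoxol-3(1H)-one (DMP), CH2Cl2, rt
Reagents that add atoms: none
Why: Hypervalent iodine oxidation of the secondary allylic alcohol gives the enone under neutral conditions that leave the esters and the carbamate intact, the ring fixing the alkene geometry.

Step 13
Reactants: 18 N-Boc enone (1S,3S,5S,16S,8E)
Product: 20 CNP0120442.1 (1S,3S,5S,16S,8E), via silyl carbamate 19 (not isolated)
Conditions: Me3SiOTf, 2,6-lutidine, CH2Cl2, 0 °C; then MeOH
Reagents that add atoms: none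
Why: Silylative Boc cleavage (O-silylation, loss of isobutene, then methanolysis and decarboxylation of the silyl carbamate) works under buffered conditions that spare the acid-labile tertiary acetate, where trifluoroacetic acid would not.

Compound list

1 | 2-iodocyclopent-2-en-1-one | O=C1CCC=C1I | starting material
2 | tert-butyl(dimethyl)(prop-2-en-1-yloxy)silane | C=CCO[Si](C)(C)C(C)(C)C | starting material
3 | 9-[3-(tert-butyldimethylsilyloxy)propyl]-9-borabicyclo[3.3.1]nonane | CC(C)(C)[Si](C)(C)OCCCB1C2CCCC1CCC2 | intermediate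
4 | 2-[3-(tert-butyldimethylsilyloxy)propyl]cyclopent-2-en-1-one | O=C1CCC=C1CCCO[Si](C)(C)C(C)(C)C | intermediate
5 | 3-methylbut-2-enal | CC(C)=CC=O | starting material
6 | (E)-[(3-methylbuta-1,3-dien-1-yl)oxy]tri(propan-2-yl)silane | C=C(C)/C=C/O[Si](C(C)C)(C(C)C)C(C)C | intermediate
7 | (3aR,7S,7aR)-7a-[3-(tert-butyldimethylsilyloxy)propyl]-5-methyl-7-(triisopropylsilyloxy)-2,3,3a,4,7,7a-hexahydro-1H-inden-1-one (route locants 1S,5R,16R) | CC(C)[Si](C(C)C)(C(C)C)O[C@H]1C=C(C)C[C@H]2CCC(=O)[C@@]12CCCO[Si](C)(C)C(C)(C)C | intermediate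
8 | [3-(tert-butoxycarbonylamino)propyl]triphenylphosphonium bromide | CC(C)(C)OC(=O)NCCC[P+](c1ccccc1)(c1ccccc1)c1ccccc1.[Br-] | starting material
9 | potassium salt of tert-butyl [3-(triphenylphosphoranylidene)propyl]carbamate (N-deprotonated ylide) | CC(C)(C)OC(=O)[N-]CCC=P(c1ccccc1)(c1ccccc1)c1ccccc1.[K+] | intermediate
10 | Boc-aminopropylidene compound (1S,5R,16S,8Z): 7 with C8=O replaced by C8=C9H–C10H2–C11H2–NHBoc, C10 syn to C16 | CC(C)[Si](C(C)C)(C(C)C)O[C@H]1C=C(C)C[C@H]2CC/C(=C/CCNC(=O)OC(C)(C)C)[C@@]12CCCO[Si](C)(C)C(C)(C)C | intermediate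
11 | bromide (1S,5R,16S,8Z): 10 with C13–Br | CC(C)[Si](C(C)C)(C(C)C)O[C@H]1C=C(C)C[C@H]2CC/C(=C/CCNC(=O)OC(C)(C)C)[C@@]12CCCBr | intermediate
12 | tricyclic N-Boc azonane (1S,5R,16S,8Z) with C1–OSi(iPr)3 and C2=C3(CH3) | CC(C)[Si](C(C)C)(C(C)C)O[C@H]1C=C(C)C[C@H]2CC/C3=C/CCN(C(=O)OC(C)(C)C)CCC[C@@]321 | intermediate
13 | allylic alcohol (1S,5R,16S,8Z): 12 with free C1–OH | O[C@H]1C=C(C)C[C@H]2CC/C3=C/CCN(C(=O)OC(C)(C)C)CCC[C@@]321 | intermediate
14 | epoxy alcohol (1R,2R,3S,5R,16S,8Z): C2–C3 epoxide cis to C1–OH | O[C@H]1[C@H]2O[C@@]2(C)C[C@H]3CC/C4=C/CCN(C(=O)OC(C)(C)C)CCC[C@@]431 | intermediate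
15 | cis-1,3-diol (1S,3S,5R,16S,8Z) | O[C@H]1C[C@@](C)(O)C[C@H]2CC/C3=C/CCN(C(=O)OC(C)(C)C)CCC[C@@]321 | intermediate
16 | diacetate (1S,3S,5R,16S,8Z) | CC(=O)O[C@H]1C[C@@](C)(OC(C)=O)C[C@H]2CC/C3=C/CCN(C(=O)OC(C)(C)C)CCC[C@@]321 | intermediate
17 | C7 allylic alcohol (1S,3S,5R,16S; C7 epimers, C7 left undefined) | CC(=O)O[C@H]1C[C@@](C)(OC(C)=O)C[C@H]2CC(O)/C3=C/CCN(C(=O)OC(C)(C)C)CCC[C@@]321 | intermediate
18 | N-Boc enone (1S,3S,5S,16S,8E) | CC(=O)O[C@H]1C[C@@](C)(OC(C)=O)C[C@H]2CC(=O)/C3=C/CCN(C(=O)OC(C)(C)C)CCC[C@@]321 | intermediate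
19 | N-(trimethylsilyloxycarbonyl) enone (1S,3S,5S,16S,8E) | CC(=O)O[C@H]1C[C@@](C)(OC(C)=O)C[C@H]2CC(=O)/C3=C/CCN(C(=O)O[Si](C)(C)C)CCC[C@@]321 | intermediate
20 | CNP0120442.1: (1S,3S,5S,16S,8E)-1,3-diacetoxy-3-methyl amino enone, free N12–H | CC(=O)O[C@H]1C[C@@](C)(OC(C)=O)C[C@H]2CC(=O)/C3=C/CCNCCC[C@@]321 | target

Total step count: 13. Longest linear sequence: 12 steps (steps 1 and 3–13; step 2 is a one-step side branch).

Steps most likely to fail

Step 3. The α-alkyl group weakens both the activation and the facial discrimination of the enone by the catalyst, and the silyl dienol ether may add in a stepwise Mukaiyama–Michael fashion that stops short of ring closure. The fallback moves the stereocontrol into the dienophile and sets out from borane 3 and diene 6. Commercial (R)-4-(tert-butyldimethylsilyloxy)cyclopent-2-en-1-one F1 is iodinated (I2, pyridine, CH2Cl2) to (R)-2-iodo-4-(tert-butyldimethylsilyloxy)cyclopent-2-en-1-one F2. Coupling with 3 under the conditions of step 1 gives (R)-4-(tert-butyldimethylsilyloxy)-2-[3-(tert-butyldimethylsilyloxy)propyl]cyclopent-2-en-1-one F3. An achiral Lewis acid (Me2AlCl, CH2Cl2, −78 → −20 °C) then promotes the Diels–Alder reaction with 6, the diene adding anti to the C6 silyloxy group to give the C6-silyloxy adduct F4. Elimination with 1,8-diazabicyclo[5.4.0]undec-7-ene gives the C6=C7 enone F5, and conjugate reduction with [(Ph3P)CuH]6 comes back to the route at 7.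

Step 4. Attack of the bulky ylide on the neopentyl ketone can be outrun by enolisation towards C7, and the oxaphosphetane may form with the chain anti to C16, which gives an alkene that cannot cyclise. The fallback forms C8=C9 and the azonane together by carbonyl coupling and sets out from 7. Ph3PBr2 gives the bromo ketone F6. Heating with excess 3,3-diethoxypropan-1-amine (K2CO3, MeCN) gives the secondary amine F7, which is protected at once (Boc2O) as the N-Boc acetal F8. Mild acid hydrolysis (pyridinium p-toluenesulfonate, acetone/H2O) gives the keto aldehyde F9. Intramolecular McMurry coupling (TiCl3(DME)1.5, Zn–Cu couple, DME, reflux, slow addition), in which the ring enforces the alkene geometry, comes back to the route at 12.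

Step 6. Closure of the nine-membered ring is slow, so E2 elimination of the bromide and intermolecular N-alkylation can take over. The fallback closes the ring by reductive amination and sets out from 10. Selective cleavage of the primary silyl ether (HF·pyridine, pyridine, THF) gives the primary alcohol F10, and DMP oxidation gives the aldehyde F11. Silylative Boc removal (Me3SiOTf, 2,6-lutidine; MeOH) followed by NaBH(OAc)3 and AcOH in dilute 1,2-dichloroethane closes the ring through the cyclic iminium ion to the secondary amine F12. Boc2O and Et3N come back to the route at 12.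

Further compounds

F1 | step 3 | (R)-4-(tert-butyldimethylsilyloxy)cyclopent-2-en-1-one | O=C1C=C[C@H](O[Si](C)(C)C(C)(C)C)C1
F2 | step 3 | (R)-2-iodo-4-(tert-butyldimethylsilyloxy)cyclopent-2-en-1-one | O=C1C(I)=C[C@H](O[Si](C)(C)C(C)(C)C)C1
F3 | step 3 | (R)-4-(tert-butyldimethylsilyloxy)-2-[3-(tert-butyldimethylsilyloxy)propyl]cyclopent-2-en-1-one | O=C1C(CCCO[Si](C)(C)C(C)(C)C)=C[C@H](O[Si](C)(C)C(C)(C)C)C1
F4 | step 3 | C6-silyloxy Diels–Alder adduct: 7 with OSi(tBu)Me2 at C6 (6R), anti to C4 | CC(C)[Si](C(C)C)(C(C)C)O[C@H]1C=C(C)C[C@H]2[C@H](O[Si](C)(C)C(C)(C)C)CC(=O)[C@@]12CCCO[Si](C)(C)C(C)(C)C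
F5 | step 3 | C6=C7 enone: 7 with a C6=C7 double bond | CC(C)[Si](C(C)C)(C(C)C)O[C@H]1C=C(C)C[C@H]2C=CC(=O)[C@@]12CCCO[Si](C)(C)C(C)(C)C
F6 | step 4 | bromo ketone: 7 with C13–Br | CC(C)[Si](C(C)C)(C(C)C)O[C@H]1C=C(C)C[C@H]2CCC(=O)[C@@]12CCCBr
F7 | step 4 | secondary amine: C13–NH–CH2CH2CH(OEt)2 | CC(C)[Si](C(C)C)(C(C)C)O[C@H]1C=C(C)C[C@H]2CCC(=O)[C@@]12CCCNCCC(OCC)OCC
F8 | step 4 | N-Boc acetal | CC(C)[Si](C(C)C)(C(C)C)O[C@H]1C=C(C)C[C@H]2CCC(=O)[C@@]12CCCN(CCC(OCC)OCC)C(=O)OC(C)(C)C
F9 | step 4 | keto aldehyde (C8 ketone, C9 aldehyde) | CC(C)[Si](C(C)C)(C(C)C)O[C@H]1C=C(C)C[C@H]2CCC(=O)[C@@]12CCCN(CCC=O)C(=O)OC(C)(C)C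
F10 | step 6 | primary alcohol: 10 with C13–OH | CC(C)[Si](C(C)C)(C(C)C)O[C@H]1C=C(C)C[C@H]2CC/C(=C/CCNC(=O)OC(C)(C)C)[C@@]12CCCO
F11 | step 6 | aldehyde: 10 with C13 as CHO | CC(C)[Si](C(C)C)(C(C)C)O[C@H]1C=C(C)C[C@H]2CC/C(=C/CCNC(=O)OC(C)(C)C)[C@@]12CCC=O
F12 | step 6 | tricyclic secondary amine: 12 without Boc | CC(C)[Si](C(C)C)(C(C)C)O[C@H]1C=C(C)C[C@H]2CC/C3=C/CCNCCC[C@@]321
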